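The retrosynthesis goes back from the target by saponification, reduction of a ketone at the secondary carbinol, and removal of both oxygens (Kornblum–DeLaMare, singlet oxygen) to a tetracyclic cyclohexa-1,3-diene ester. The diene ring is then cut at the two bonds that join it to the cyclopentane (future tertiary carbinol C to ring-fusion CH, future secondary carbinol C to ring-fusion CH). This is the retron of a 2-pyrone + alkene [4+2] with loss of CO2.
Enabling feature: the ring that carries CO2H is a 1,4-dioxygenated cyclohex-2-ene whose C(OH)–C(CO2H)=CH–CH(OH) chain maps onto C6–C5–C4–C3 of a coumalate. The edge it shares with the cyclopentane is the C=C of a bicyclo[3.2.0]heptene. The cis-CH=CH of the other cyclohexene, together with two cyclobutane carbons, is a ready four-atom tether on the concave face.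
Forward order: an acyclic C15 hydroxy acid gives the cyclobutanone and the cyclopentene together (vinylketene [2+2]). One-carbon homologation and a Z-Wittig union with a formyl coumalate follow, then both cyclohexene rings form at once (key step), then oxygenation, epimerisation, reduction and hydrolysis.
Stereochemistry: the E-alkene geometry puts octyl trans to the ring CH2, and a sulfoximine resolution gives the absolute configuration. Convex-face hydroboration sets the side-chain carbon, the tether fixes the face of the cycloaddition, and 1O2 adds anti to the five-membered ring to set the tertiary carbinol.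
A concerted addition to a cyclopentene can only give a cis 6/5 fusion, whereas the target is trans there. The CH next to the later ketone is therefore epimerised under thermodynamic control, and the ketone is then reduced from its equatorial side.

Key step: step 13

Assumption: which of the two chromatographically separated adducts of step 5 holds the (1R,5R,7R) skeleton is to be assigned (X-ray or CD) before it is carried on. The numbering of ketone 9 (C1/C5 ring fusion, C3=C4, C6, C7) is kept for all bicyclic intermediates.

Step 1
Reactants: 1 (E)-undec-2-en-1-ol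
Product: 2 (E)-1-bromoundec-2-ene
Conditions: PBr3, Et2O, 0 °C
Reagents that add atoms: phosphorus tribromide, BrP(Br)Br
Why: SN2 displacement of the phosphite ester of a primary allylic alcohol at low temperature should keep the E geometry and avoid allylic transposition.

Step 2
Reactants: 2 (E)-1-bromoundec-2-ene; 3 methyl acetoacetate
Product: 5 methyl (E)-3-oxopentadec-6-enoate, via acetoacetate dianion 4 (not isolated)
Conditions: 3, NaH, THF, 0 °C; n-BuLi, 0 °C; then 2, 0 °C to rt; aq HCl
Reagents that add atoms: none
Why: Weiler dianion alkylation takes place at the more nucleophilic terminal carbon and by direct SN2 on the primary allylic bromide, so the C15 chain with its E-alkene should arise in one operation.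

Step 3
Reactants: 5 methyl (E)-3-oxopentadec-6-enoate
Product: 7 (E)-3-hydroxypentadec-6-enoic acid (racemic at C3), via hydroxy ester 6 (not isolated)
Conditions: NaBH4, MeOH, 0 °C; then aq KOH, rt; then aq HCl
Reagents that add atoms: potassium hydroxide, [K+].[OH-]
Why: Borohydride reduction of the ketone followed by saponification in the same flask is routine, and the carbinol configuration is irrelevant because this centre becomes sp2 in step 4.

Step 4
Reactants: 7 (E)-3-hydroxypentadec-6-enoic acid
Product: 9 rac-7-exo-octyl-cis-bicyclo[3.2.0]hept-3-en-6-one, via vinylketene 8 (not isolated)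
Conditions: Ac2O, KOAc, rt, then reflux
Reagents that add atoms: none
Why: Acetylation, beta-elimination and loss of acetic acid from the mixed anhydride give an alpha,beta-unsaturated ketene that undergoes the known intramolecular ketene–alkene [2+2] cycloaddition of 3-hydroxy-6-alkenoic acids, in which the three-atom tether forces the cis 4/5 fusion and suprafacial addition to the E-alkene places octyl trans to the ring CH2 (exo, also the more stable epimer next to the ketone).

Step 5
Reactants: 9 rac-7-exo-octyl-cis-bicyclo[3.2.0]hept-3-en-6-one; 10 (S)-N,S-dimethyl-S-phenylsulfoximine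
Product: 12 beta-hydroxysulfoximine of the (1R,5R,7R)-ketone (6-endo-OH, 6-exo-CH2S(O)(NMe)Ph), via lithiated sulfoximine 11 (not isolated)
Conditions: 10, n-BuLi, THF, −78 °C; then 9, −78 °C; H2O; separation on SiO2
Reagents that add atoms: none
Why: Johnson resolution, in which 1,2-addition from the convex face turns each ketone enantiomer into one diastereomer, so chromatography should deliver the single enantiomeric series.

Step 6
Reactants: 12 beta-hydroxysulfoximine
Product: 13 (1R,5R,7R series) 6-methylidene-7-exo-octylbicyclo[3.2.0]hept-3-ene
Conditions: Al(Hg), AcOH, THF/H2O, rt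
Reagents that add atoms: none
Why: Johnson reductive elimination of a beta-hydroxysulfoximine gives the methylidene compound, does not touch the isolated cyclopentene and leaves the three ring stereocentres unchanged.

Step 7
Reactants: 13 6-methylidene-7-exo-octylbicyclo[3.2.0]hept-3-ene
Product: 15 (7-exo-octylbicyclo[3.2.0]hept-3-en-6-endo-yl)methanol, via B-alkyl-9-BBN adduct 14 (not isolated)
Conditions: 9-BBN, THF, 0 °C to rt; then NaOH, H2O2
Reagents that add atoms: hydrogen peroxide, OO
Why: In this Brown hydroboration–oxidation 9-BBN strongly prefers the 1,1-disubstituted alkene over the cyclopentene, and its approach from the convex face delivers H exo, so the CH2OH arm should end up endo and trans to octyl.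

Step 8
Reactants: 15 (7-exo-octylbicyclo[3.2.0]hept-3-en-6-endo-yl)methanol
Product: 16 6-endo-(iodomethyl)-7-exo-octylbicyclo[3.2.0]hept-3-ene
Conditions: I2, PPh3, imidazole, CH2Cl2, 0 °C
Reagents that add atoms: iodine, II
Why: Appel-type (Garegg–Samuelsson) iodination of a primary alcohol is neutral and takes place away from the stereocentres.

Step 9
Reactants: 16 6-endo-(iodomethyl)-7-exo-octylbicyclo[3.2.0]hept-3-ene
Product: 17 [(7-exo-octylbicyclo[3.2.0]hept-3-en-6-endo-yl)methyl]triphenylphosphonium iodide
Conditions: PPh3, MeCN, reflux
Reagents that add atoms: triphenylphosphine, c1ccc(cc1)P(c1ccccc1)c1ccccc1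
Why: SN2 quaternisation of a primary iodide gives the salt of a non-stabilised ylide, and it avoids an epimerisable cyclobutanecarbaldehyde.

Step 10
Reactants: 3 methyl acetoacetate; 18 methyl propiolate
Product: 20 methyl 6-methyl-2-oxo-2H-pyran-5-carboxylate, via acetylglutaconate 19 (not isolated)
Conditions: NaOMe (cat), MeOH, 0 °C to rt; then p-TsOH (cat), PhMe, reflux
Reagents that add atoms: none
Why: Michael addition of the beta-keto ester to the alkynoate followed by enol lactonisation is the classical route to 6-alkyl coumalates and places the ester at C5 and the methyl group at C6.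

Step 11
Reactants: 20 methyl 6-methyl-2-oxo-2H-pyran-5-carboxylate
Product: 21 methyl 6-formyl-2-oxo-2H-pyran-5-carboxylate
Conditions: SeO2, 1,4-dioxane, sealed tube, heat
Reagents that add atoms: selenium dioxide, O=[Se]=O
Why: Riley oxidation of the vinylogously activated 6-methyl group of a 2-pyrone to the aldehyde is a known transformation of this ring system.

Step 12
Reactants: 17 phosphonium iodide; 21 methyl 6-formyl-2-oxo-2H-pyran-5-carboxylate
Product: 23 methyl 6-[(Z)-2-(7-exo-octylbicyclo[3.2.0]hept-3-en-6-endo-yl)ethenyl]-2-oxo-2H-pyran-5-carboxylate, via phosphorus ylide 22 (not isolated)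
Conditions: 17, NaHMDS, THF, −78 to 0 °C; then 21, −78 °C to rt, dark
Reagents that add atoms: none
Why: A Wittig reaction of a non-stabilised ylide under lithium-salt-free conditions is Z-selective through the kinetic cis-oxaphosphetane, and at −78 °C the aldehyde should outrun any addition to the pyrone ring.

Step 13
Reactants: 23 (Z)-alkenyl coumalate
Product: 25 tetracyclic triene ester (methyl cyclohexa-1,3-dienecarboxylate ring cis-fused to the cyclopentane, second ring closed over the cis-CH=CH), via bridged lactone 24 (not isolated)
Conditions: BHT (cat), 1,2-dichlorobenzene (5 mM), Ar, dark, 160–180 °C, sealed tube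
Reagents that add atoms: none
Why: The electron-poor 2-pyrone adds through C6 and C3 to the cyclopentene C=C in an inverse-electron-demand intramolecular Diels–Alder reaction to give bridged lactone 24, which loses CO2 by retro-[4+2] at the same temperature, so both C–C bonds arise in one suprafacial event and the lactone bridge is a traceless helper. The closest known reactions are thermal intramolecular 2-pyrone cycloadditions to unactivated alkenes and the coumalate + alkene route to dihydrobenzoates. The ester-bearing ring closes as the six-membered [4+2] ring, and the second cyclohexene closes as a fused six-membered ring over the four-atom tether (two cyclobutane carbons and the cis-CH=CH), which makes this a type 1 intramolecular Diels–Alder reaction with the tether at diene terminus C6. The two new ring-fusion CH centres are set cis to each other by suprafacial addition and lie on the concave face, cis to the cyclobutane bonds, because the endo side chain can reach only that face, while the bridgehead centres of 24 disappear with CO2, so the orientation of the lactone bridge does not matter. Regiochemistry (C6 to the alkene carbon next to the ring fusion) is fixed by the tether length, only the Z-alkene can reach the cyclopentene, and the alkenyl group lies trans to C4 across C5=C6, so the conjugated system has no 6π or 1,7-H shift pathway; high dilution, BHT and exclusion of O2 guard against dimerisation and aromatisation. The cis 6/5 fusion is inherent to the concerted event and is corrected in step 14.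

Step 14
Reactants: 25 tetracyclic triene ester
Product: 28 trans-fused gamma-hydroxy enone ester, via endoperoxide 26 (not isolated), via cis-fused hydroxy enone 27 (not isolated)
Conditions: O2, TPP (cat), visible light, CH2Cl2, −20 °C; Ar purge; then DBU, 0 °C to rt
Reagents that add atoms: dioxygen, O=O
Why: Singlet oxygen adds [4+2] to the s-cis homoannular diene from the face that bears only the two ring-fusion H atoms (anti to the cyclopentane) and so sets the tertiary C–O cis to the neighbouring ring-fusion H, after which DBU removes the only H on a peroxide carbon (Kornblum–DeLaMare rearrangement) and equilibrates the CH alpha to the new ketone, the trans 6/5 fusion being favoured because three rings that share one carbon can all be staggered only with an odd number of trans fusions, whereas all-cis 27 keeps a boat ring.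

Step 15
Reactants: 28 trans-fused gamma-hydroxy enone ester
Product: 29 cis-1,4-diol methyl ester (methyl ester of the target)
Conditions: L-Selectride, THF, −78 °C; then H2O
Reagents that add atoms: none
Why: In this 1,2-reduction by a bulky trialkylborohydride the beta-carbon of the enone is fully substituted, so conjugate attack is slowed, and the equatorial trajectory avoids the axial ring-fusion H on the other face, which should give the pseudoaxial alcohol cis to the tertiary OH.

Step 16
Reactants: 29 cis-1,4-diol methyl ester
Product: 30 target acid CNP0106718.3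
Conditions: LiOH, THF/MeOH/H2O, rt; then dilute HCl to pH 4, 0 °C
Reagents that add atoms: lithium hydroxide, [Li+].[OH-]
Why: Saponification of the unsaturated methyl ester touches no stereocentre, the acid cannot lactonise onto the secondary OH (it lies trans across the ring C=C), and the cold, mild acidification spares the bis-allylic tertiary alcohol.

Compound list
1 | (E)-undec-2-en-1-ol | CCCCCCCC/C=C/CO | starting material
2 | (E)-1-bromoundec-2-ene | CCCCCCCC/C=C/CBr | intermediate
3 | methyl acetoacetate | CC(=O)CC(=O)OC | starting material
4 | acetoacetate dianion (Na/Li) | [Na+].[Li+].[CH2-]C(=O)[CH-]C(=O)OC | intermediate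
5 | methyl (E)-3-oxopentadec-6-enoate | CCCCCCCC/C=C/CCC(=O)CC(=O)OC | intermediate
6 | methyl (E)-3-hydroxypentadec-6-enoate (racemic) | CCCCCCCC/C=C/CCC(O)CC(=O)OC | intermediate
7 | (E)-3-hydroxypentadec-6-enoic acid (racemic) | CCCCCCCC/C=C/CCC(O)CC(=O)O | intermediate
8 | (3Z,6E)-pentadeca-1,3,6-trien-1-one (vinylketene) | CCCCCCCC/C=C/C/C=C\C=C=O | intermediate
9 | 7-exo-octyl-cis-bicyclo[3.2.0]hept-3-en-6-one (racemic; the (1R,5R,7R) enantiomer that is carried on is drawn) | CCCCCCCC[C@H]1C(=O)[C@@H]2C=CC[C@H]12 | intermediate
10 | (S)-N,S-dimethyl-S-phenylsulfoximine | CN=[S@](=O)(C)c1ccccc1 | starting material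
11 | lithiated (S)-sulfoximine | [Li]C[S@@](=O)(=NC)c1ccccc1 | intermediate
12 | beta-hydroxysulfoximine of the (1R,5R,7R)-ketone (6-endo-OH) | CCCCCCCC[C@H]1[C@@](O)(C[S@@](=O)(=NC)c3ccccc3)[C@@H]2C=CC[C@H]12 | intermediate
13 | 6-methylidene-7-exo-octylbicyclo[3.2.0]hept-3-ene | CCCCCCCC[C@H]1C(=C)[C@@H]2C=CC[C@H]12 | intermediate
14 | B-alkyl-9-BBN adduct (6-endo-CH2B) | CCCCCCCC[C@H]1[C@H](CB3C4CCCC3CCC4)[C@@H]2C=CC[C@H]12 | intermediate
15 | (7-exo-octylbicyclo[3.2.0]hept-3-en-6-endo-yl)methanol | CCCCCCCC[C@H]1[C@H](CO)[C@@H]2C=CC[C@H]12 | intermediate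
16 | 6-endo-(iodomethyl)-7-exo-octylbicyclo[3.2.0]hept-3-ene | CCCCCCCC[C@H]1[C@H](CI)[C@@H]2C=CC[C@H]12 | intermediate
17 | [(7-exo-octylbicyclo[3.2.0]hept-3-en-6-endo-yl)methyl]triphenylphosphonium iodide | CCCCCCCC[C@H]1[C@H](C[P+](c3ccccc3)(c3ccccc3)c3ccccc3)[C@@H]2C=CC[C@H]12.[I-] | intermediate
18 | methyl propiolate | C#CC(=O)OC | starting material
19 | dimethyl 4-acetylpent-2-enedioate (acetylglutaconate) | COC(=O)/C=C/C(C(C)=O)C(=O)OC | intermediate
20 | methyl 6-methyl-2-oxo-2H-pyran-5-carboxylate | CC1=C(C(=O)OC)C=CC(=O)O1 | intermediate
21 | methyl 6-formyl-2-oxo-2H-pyran-5-carboxylate | O=CC1=C(C(=O)OC)C=CC(=O)O1 | intermediate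
22 | phosphorus ylide from 17 | CCCCCCCC[C@H]1[C@H](C=P(c3ccccc3)(c3ccccc3)c3ccccc3)[C@@H]2C=CC[C@H]12 | intermediate
23 | (Z)-alkenyl coumalate | CCCCCCCC[C@H]1[C@H](/C=C\C3=C(C(=O)OC)C=CC(=O)O3)[C@@H]2C=CC[C@H]12 | intermediate
24 | bridged bicyclo[2.2.2] lactone (lactone bridge drawn anti to the cyclopentane) | CCCCCCCC[C@H]1[C@@H]2C=C[C@]3(O5)C(C(=O)OC)=C[C@@H](C5=O)[C@@H]4C[C@H]1[C@H]2[C@@H]43 | intermediate
25 | tetracyclic triene ester (cis 6/5 fusion) | CCCCCCCC[C@H]1[C@@H]2C=CC3=C(C(=O)OC)C=C[C@@H]4C[C@H]1[C@H]2[C@@H]43 | intermediate
26 | endoperoxide (O–O bridge syn to the ring-fusion H atoms) | CCCCCCCC[C@H]1[C@@H]2C=C[C@]3(O5)C(C(=O)OC)=C[C@@H](O5)[C@@H]4C[C@H]1[C@H]2[C@@H]43 | intermediate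
27 | cis-fused gamma-hydroxy enone ester | CCCCCCCC[C@H]1[C@@H]2C=C[C@]3(O)C(C(=O)OC)=CC(=O)[C@@H]4C[C@H]1[C@H]2[C@@H]43 | intermediate
28 | trans-fused gamma-hydroxy enone ester | CCCCCCCC[C@H]1[C@@H]2C=C[C@]3(O)C(C(=O)OC)=CC(=O)[C@H]4C[C@H]1[C@H]2[C@@H]43 | intermediate
29 | cis-1,4-diol methyl ester | CCCCCCCC[C@H]1[C@@H]2C=C[C@]3(O)C(C(=O)OC)=C[C@@H](O)[C@H]4C[C@H]1[C@H]2[C@@H]43 | intermediate
30 | target acid CNP0106718.3 | CCCCCCCC[C@H]1[C@@H]2C=C[C@]3(O)C(C(=O)O)=C[C@@H](O)[C@H]4C[C@H]1[C@H]2[C@@H]43 | target

Total steps: 16. Longest linear sequence: 14 (steps 1–9 and 12–16).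

Steps most likely to fail

Step 13. The unactivated cyclopentene may engage the pyrone too slowly, so that Z to E isomerisation of the tether or reversion of the strained adduct competes before CO2 is lost.
The fallback uses a removable activating substituent, sets out from 20 and comes back at 25.
- Electrophilic bromination at C3 (Br2, CH2Cl2, then Et3N) gives methyl 3-bromo-6-methyl-2-oxo-2H-pyran-5-carboxylate F1, a member of the more reactive 3-bromo-2-pyrone diene class.
- Riley oxidation gives methyl 3-bromo-6-formyl-2-oxo-2H-pyran-5-carboxylate F2.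
- A Wittig reaction with ylide 22 gives the (Z)-alkenyl bromopyrone F3.
- Heating gives the bridged bromolactone F4, and loss of CO2 gives the bromotriene ester F5.
- Pd(PPh3)4-catalysed hydrodebromination with Bu3SnH then returns to 25.

Step 14. Under base the endoperoxide may fragment or lose the tertiary C–O bond with aromatisation instead of rearranging cleanly.
The fallback separates O–O cleavage from oxidation, sets out from 26 (photooxygenation stopped before the base is added) and comes back at 27.
- Thiourea in MeOH reduces the peroxide to the all-cis-fused cis-1,4-diol ester F6.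
- MnO2 oxidises only its secondary allylic alcohol to 27.
- 27 is then equilibrated to 28 with a catalytic amount of DBU in a separate operation.

Step 15. Facial selectivity may be poor, or conjugate reduction of the 4-oxo-2-enoate may compete.
The fallback accepts the opposite facial outcome and inverts it, sets out from 28 and comes back at 29.
- Luche reduction (NaBH4, CeCl3, MeOH) by axial attack gives the pseudoequatorial epi-alcohol ester F7.
- Mitsunobu reaction with 4-nitrobenzoic acid (PPh3, DIAD) inverts only the secondary carbinol to the 4-nitrobenzoate F8.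
- K2CO3 in MeOH then releases 29.

Further compounds
F1 | step 13 | methyl 3-bromo-6-methyl-2-oxo-2H-pyran-5-carboxylate | CC1=C(C(=O)OC)C=C(Br)C(=O)O1
F2 | step 13 | methyl 3-bromo-6-formyl-2-oxo-2H-pyran-5-carboxylate | O=CC1=C(C(=O)OC)C=C(Br)C(=O)O1
F3 | step 13 | (Z)-alkenyl bromopyrone | CCCCCCCC[C@H]1[C@H](/C=C\C3=C(C(=O)OC)C=C(Br)C(=O)O3)[C@@H]2C=CC[C@H]12
F4 | step 13 | bridged bromolactone | CCCCCCCC[C@H]1[C@@H]2C=C[C@]3(O5)C(C(=O)OC)=C[C@@](Br)(C5=O)[C@@H]4C[C@H]1[C@H]2[C@@H]43
F5 | step 13 | bromotriene ester | CCCCCCCC[C@H]1[C@@H]2C=CC3=C(C(=O)OC)C=C(Br)[C@@H]4C[C@H]1[C@H]2[C@@H]43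
F6 | step 14 | all-cis-fused cis-1,4-diol ester | CCCCCCCC[C@H]1[C@@H]2C=C[C@]3(O)C(C(=O)OC)=C[C@@H](O)[C@@H]4C[C@H]1[C@H]2[C@@H]43
F7 | step 15 | pseudoequatorial epi-alcohol ester | CCCCCCCC[C@H]1[C@@H]2C=C[C@]3(O)C(C(=O)OC)=C[C@H](O)[C@H]4C[C@H]1[C@H]2[C@@H]43
F8 | step 15 | inverted 4-nitrobenzoate | CCCCCCCC[C@H]1[C@@H]2C=C[C@]3(O)C(C(=O)OC)=C[C@@H](OC(=O)c5ccc(cc5)[N+](=O)[O-])[C@H]4C[C@H]1[C@H]2[C@@H]43
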